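**Retrosynthetic overview**

1. Numbering (labdane): ring A = C1–C5 + C10, ring B = C5–C10; C4 carries the gem-dimethyl group, C10 the angular methyl, C9 the side chain C11–C16. The 7-acetate goes on last (acylation of the equatorial 7β-OH of a 6β,7β,8α-triol), and the (12E)-diene comes from a C12 lactol by two Wittig reactions.
2. The triol comes from an 8-methyl-Δ7-6-ketone in ring B: α-face hydride at C6, α-face dihydroxylation of C7=C8, then oxidation/reduction at C7; the C12 ester is parked as a temporary 8α,12-lactone.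
3. Key disconnection: ring A is taken apart as a formal [3+3], bonds C1–C2 and C4–C5, into a cyclopropyl ketone (cyclopropane C1–C5–C10 fused to ring B, carbonyl at C6) and the C5 allylboronate CH2=CH–C(CH3)2–Bpin (C2, C3, C4 and both C4 methyls).
4. Enabling feature: the quaternary C10 lies between C1 and C5, and C5 is α to the C6 oxygen. C1 and C5 can therefore be stored in one strained three-membered ring next to a C6 ketone, whose reductive opening frees a C1 radical and a C5 enolate together; ring A itself carries only the gem-dimethyl group, which an isoprene-type unit supplies.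
5. Ring order: ring B (from cyclohex-2-enone; the C8 methyl centre is set by Cu catalysis and relayed to C9, C10, C5, C6, C7, C8) → temporary cyclopropane → ring A (key step) → temporary lactone, opened for the side chain.

Key step: step 9

Remark: α/β and C-numbers in the Why lines use the labdane numbering above; compound names use systematic numbering.

**Step 1**
Reactants: 1 cyclohex-2-en-1-one; 2 tert-butyl bromoacetate
Product: 4 tert-butyl 2-[(1S,2R)-2-methyl-6-oxocyclohexyl]acetate, via methylzinc enolate 3 (not isolated)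
Conditions: Me2Zn, Cu(OTf)2 (2 mol%), BINOL-derived phosphoramidite ligand (4 mol%; the enantiomer that gives the R methyl centre), toluene, −30 °C; then 2, DMPU, 0 °C to rt
Reagents that add atoms: dimethylzinc, C[Zn]C
Why: Copper-catalysed asymmetric conjugate addition should set the methyl-bearing carbon (C8) under ligand control, and alkylation of the zinc enolate anti to that methyl group should set C9 trans to it by substrate control (tandem conjugate addition–enolate alkylation).

**Step 2**
Reactants: 4 tert-butyl 2-[(1S,2R)-2-methyl-6-oxocyclohexyl]acetate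
Product: 6 tert-butyl 2-[(1S,6R)-6-methyl-2-oxocyclohex-3-en-1-yl]acetate, via lithium enolate 5 (not isolated)
Conditions: LiN(i-Pr)2, THF, −78 °C; then N-tert-butylbenzenesulfinimidoyl chloride, −78 °C
Reagents that add atoms: none
Why: Kinetic deprotonation should take the unsubstituted α-CH2 (C5), and sulfinimidoyl chloride dehydrogenation of that enolate should give the enone without touching the two stereocentres or the ester.

**Step 3**
Reactants: 6 tert-butyl 2-[(1S,6R)-6-methyl-2-oxocyclohex-3-en-1-yl]acetate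
Product: 7 tert-butyl 2-[(1S,6R)-2-hydroxy-2,6-dimethylcyclohex-3-en-1-yl]acetate (both carbinol epimers)
Conditions: MeLi, CeCl3, THF, −78 °C; NH4Cl quench at −78 °C
Reagents that add atoms: methyllithium, [Li]C
Why: The organocerium reagent should add 1,2 to the enone carbonyl and leave the tert-butyl ester alone (organocerium carbonyl addition); the new carbinol centre is destroyed in step 4, so its configuration is irrelevant.

**Step 4**
Reactants: 7 tert-butyl 2-[(1S,6R)-2-hydroxy-2,6-dimethylcyclohex-3-en-1-yl]acetate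
Product: 8 tert-butyl 2-[(1S,6R)-2,6-dimethyl-4-oxocyclohex-2-en-1-yl]acetate
Conditions: pyridinium chlorochromate (C5H5NH)[CrO3Cl], 4 Å molecular sieves, CH2Cl2, rt
Reagents that add atoms: pyridinium chlorochromate, [O-][Cr](=O)(=O)Cl.c1cc[nH+]cc1
Why: The chromate ester of the tertiary allylic alcohol should undergo a [3,3] shift and oxidation (oxidative 1,3-transposition), which moves the oxygen to C6 and leaves the methyl group on the β-carbon C10; no stereocentre is formed.

**Step 5**
Reactants: 8 tert-butyl 2-[(1S,6R)-2,6-dimethyl-4-oxocyclohex-2-en-1-yl]acetate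
Product: 9 tert-butyl 2-[(1S,4S,6R)-4-hydroxy-2,6-dimethylcyclohex-2-en-1-yl]acetate
Conditions: NaBH4, CeCl3·7H2O, MeOH, −40 to 0 °C
Reagents that add atoms: none
Why: Luche 1,2-reduction should deliver hydride anti to the ring methyl group two carbons away (as in the carvone to cis-carveol case), so the C6 hydroxyl ends up cis to that methyl group, on the face where the cyclopropane is wanted (substrate control).

**Step 6**
Reactants: 9 tert-butyl 2-[(1S,4S,6R)-4-hydroxy-2,6-dimethylcyclohex-2-en-1-yl]acetate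
Product: 10 tert-butyl 2-[(1R,2S,3R,5S,6R)-5-hydroxy-1,3-dimethylbicyclo[4.1.0]heptan-2-yl]acetate
Conditions: Et2Zn, CH2I2, CH2Cl2, 0 °C
Reagents that add atoms: diiodomethane, ICI
Why: The zinc alkoxide should deliver the carbenoid to its own face (hydroxyl-directed Simmons–Smith cyclopropanation), which sets C5 and the quaternary C10 together and puts the new methylene (C1) anti to the acetate arm.

**Step 7**
Reactants: 10 tert-butyl 2-[(1R,2S,3R,5S,6R)-5-hydroxy-1,3-dimethylbicyclo[4.1.0]heptan-2-yl]acetate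
Product: 11 tert-butyl 2-[(1R,2S,3R,6R)-1,3-dimethyl-5-oxobicyclo[4.1.0]heptan-2-yl]acetate
Conditions: Dess–Martin periodinane, NaHCO3, CH2Cl2, rt
Reagents that add atoms: none
Why: Dess–Martin oxidation of the secondary cyclopropylcarbinol should give the cyclopropyl ketone under buffered conditions that spare the cyclopropane and the ester.

**Step 8**
Reactants: 12 (3-methylbut-2-en-1-yl)magnesium chloride; 13 2-isopropoxy-4,4,5,5-tetramethyl-1,3,2-dioxaborolane
Product: 14 4,4,5,5-tetramethyl-2-(2-methylbut-3-en-2-yl)-1,3,2-dioxaborolane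
Conditions: THF, −78 °C to rt; aq. NH4Cl
Reagents that add atoms: none
Why: The allylic Grignard reagent should attack boron through its γ-carbon (SE2′ borylation of a prenyl metal) to give the tertiary allylboronic ester, which as a pinacol ester should not undergo 1,3-boron shift at room temperature.

**Step 9**
Reactants: 11 tert-butyl 2-[(1R,2S,3R,6R)-1,3-dimethyl-5-oxobicyclo[4.1.0]heptan-2-yl]acetate; 14 4,4,5,5-tetramethyl-2-(2-methylbut-3-en-2-yl)-1,3,2-dioxaborolane
Product: 15 tert-butyl 2-[(1S,2R,4aS,8aR)-2,5,5,8a-tetramethyl-4-oxo-6-(4,4,5,5-tetramethyl-1,3,2-dioxaborolan-2-yl)decahydronaphthalen-1-yl]acetate (both epimers at the boron-bearing carbon)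
Conditions: SmI2 (25 mol%), Sm metal (25 mol%), 14 (5 equiv), THF (0.05 M), 55 °C; then DBU, rt
Reagents that add atoms: none
Why: Proposed new method: SmI2 (divalent samarium) should reduce 11 to its ketyl, whose strained exocyclic cyclopropane bond C1–C5 opens to a trivalent samarium enolate (C5=C6) and a primary C1 radical; this radical adds to the CH2 terminus of 14 (bond C1–C2), the β-boryl radical at C3 undergoes a 1,2-boron shift to the tertiary C4 radical, and that radical closes onto the enolate carbon C5 (bond C4–C5) to a ketyl that returns its electron to samarium. The closest known reactions are the SmI2-catalysed formal [3+2] coupling of alkyl cyclopropyl ketones with alkenes and the radical 1,3-difunctionalisation of α,α-dialkyl allylboronic esters through a 1,2-boron shift; their merger into a formal [3+3] has not been shown. Ring A is closed by 6-exo-trig attack of the C4 radical on C5 after the intermolecular C1–C2 addition. C10 is carried unchanged from 11, C5 is formed α to the C6 carbonyl and is therefore set thermodynamically by DBU as the trans ring fusion, and the boron-bearing C3 is uncontrolled and removed in step 10. The step needs cleavage of C1–C5 rather than C5–C10, addition to 14 faster than hydrogen abstraction, and boron shift before five-ring closure. These should be secured, in turn, by the overlap of the exocyclic bond with the ketyl in the rigid bicycle, by excess 14 together with an acetate arm that has no 1,5-hydrogen and no radical acceptor, and by the congestion of direct closure next to the C(CH3)2Bpin group plus the gain in radical stability.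

**Step 10**
Reactants: 15 tert-butyl 2-[(1S,2R,4aS,8aR)-2,5,5,8a-tetramethyl-4-oxo-6-(4,4,5,5-tetramethyl-1,3,2-dioxaborolan-2-yl)decahydronaphthalen-1-yl]acetate
Product: 16 tert-butyl 2-[(1S,2R,4aS,8aR)-2,5,5,8a-tetramethyl-4-oxodecahydronaphthalen-1-yl]acetate
Conditions: 2-methoxy-1,3,2-benzodioxaborole (0.3 equiv), 4-tert-butylcatechol (2 equiv), di-tert-butyl hyponitrite (cat.), benzene, 70 °C
Reagents that add atoms: none
Why: In-situ exchange of the pinacol for the catechol boronic ester should allow a radical chain in which the C3 radical takes a hydrogen atom from the catechol (radical protodeboronation of an alkylboronic ester), so C3 becomes CH2 and no stereocentre is touched.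

**Step 11**
Reactants: 16 tert-butyl 2-[(1S,2R,4aS,8aR)-2,5,5,8a-tetramethyl-4-oxodecahydronaphthalen-1-yl]acetate
Product: 17 tert-butyl 2-[(1S,4aS,8aR)-2,5,5,8a-tetramethyl-4-oxo-1,4,4a,5,6,7,8,8a-octahydronaphthalen-1-yl]acetate
Conditions: IBX, DMSO/fluorobenzene, 75 °C
Reagents that add atoms: none
Why: IBX dehydrogenation of the ketone can only run toward C7–C8, because the other α-carbon (C5) has a quaternary neighbour, so the 8-methyl-Δ7-6-ketone should form and the relay stereocentre at C8 disappears.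

**Step 12**
Reactants: 17 tert-butyl 2-[(1S,4aS,8aR)-2,5,5,8a-tetramethyl-4-oxo-1,4,4a,5,6,7,8,8a-octahydronaphthalen-1-yl]acetate
Product: 18 tert-butyl 2-[(1S,4R,4aS,8aR)-4-hydroxy-2,5,5,8a-tetramethyl-1,4,4a,5,6,7,8,8a-octahydronaphthalen-1-yl]acetate
Conditions: NaBH4, CeCl3·7H2O, MeOH, 0 °C
Reagents that add atoms: none
Why: In this Luche reduction hydride should come from the α-face, because the β-face of C6 is blocked by the axial methyl groups on C4 and C10, which sets the axial 6β-hydroxyl (substrate control).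

**Step 13**
Reactants: 18 tert-butyl 2-[(1S,4R,4aS,8aR)-4-hydroxy-2,5,5,8a-tetramethyl-1,4,4a,5,6,7,8,8a-octahydronaphthalen-1-yl]acetate
Product: 20 (3aS,4R,5S,5aS,9aS,9bR)-4,5-dihydroxy-3a,6,6,9a-tetramethyldecahydronaphtho[2,1-b]furan-2(1H)-one, via triol ester 19 (not isolated)
Conditions: OsO4 (5 mol%), N-methylmorpholine N-oxide, acetone/H2O, rt; crude, then TFA, CH2Cl2, 0 °C
Reagents that add atoms: OsO4, O=[Os](=O)(=O)=O; N-methylmorpholine N-oxide, C[N+]1([O-])CCOCC1
Why: Catalytic dihydroxylation should attack C7=C8 from the α-face, anti to the allylic 6β-hydroxyl and to the axial C10 methyl, which sets 7α-OH and the tertiary 8α-OH/8β-CH3 centre; acid then closes the γ-lactone between the 8α-oxygen and the tert-butyl ester.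

**Step 14**
Reactants: 20 (3aS,4R,5S,5aS,9aS,9bR)-4,5-dihydroxy-3a,6,6,9a-tetramethyldecahydronaphtho[2,1-b]furan-2(1H)-one
Product: 21 (3aS,5S,5aS,9aS,9bR)-5-hydroxy-3a,6,6,9a-tetramethyloctahydronaphtho[2,1-b]furan-2,4-dione (the 7-ketone in labdane numbering)
Conditions: Dess–Martin periodinane (1.1 equiv), NaHCO3, CH2Cl2, 0 °C
Reagents that add atoms: none
Why: Of the two secondary alcohols only the 7α-hydroxyl is accessible, the 6β-hydroxyl being syn-axial to the methyl groups on C4, C8 and C10, so Dess–Martin oxidation should stop at the 7-ketone and erase the wrongly configured C7 centre.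

**Step 15**
Reactants: 21 (3aS,5S,5aS,9aS,9bR)-5-hydroxy-3a,6,6,9a-tetramethyloctahydronaphtho[2,1-b]furan-2,4-dione
Product: 22 (3aS,4S,5S,5aS,9aS,9bR)-4,5-dihydroxy-3a,6,6,9a-tetramethyldecahydronaphtho[2,1-b]furan-2(1H)-one
Conditions: NaBH4, MeOH/THF, −20 °C
Reagents that add atoms: none
Why: Borohydride should attack the C7 carbonyl axially from the open α-face (the β-face carries the 8β-methyl and 6β-hydroxyl), which gives the equatorial 7β-alcohol by substrate control while the lactone survives at low temperature.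

**Step 16**
Reactants: 22 (3aS,4S,5S,5aS,9aS,9bR)-4,5-dihydroxy-3a,6,6,9a-tetramethyldecahydronaphtho[2,1-b]furan-2(1H)-one
Product: 23 (3aS,4S,5S,5aS,9aS,9bR)-3a,6,6,9a-tetramethyldodecahydronaphtho[2,1-b]furan-2,4,5-triol (lactol, both anomers)
Conditions: i-Bu2AlH (4 equiv), CH2Cl2, −78 °C; Rochelle salt
Reagents that add atoms: none
Why: Half-reduction of the γ-lactone by i-Bu2AlH should stop at the lactol, the masked C12 aldehyde; the anomeric centre is lost in step 17.

**Step 17**
Reactants: 23 (3aS,4S,5S,5aS,9aS,9bR)-3a,6,6,9a-tetramethyldodecahydronaphtho[2,1-b]furan-2,4,5-triol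
Product: 24 (E)-2-methyl-4-[(1R,2S,3S,4S,4aS,8aS)-2,3,4-trihydroxy-2,5,5,8a-tetramethyldecahydronaphthalen-1-yl]but-2-enal
Conditions: Ph3P=C(CH3)CHO (3 equiv), toluene, 90 °C
Reagents that add atoms: 2-(triphenylphosphoranylidene)propanal, CC(C=O)=P(c1ccccc1)(c1ccccc1)c1ccccc1
Why: The lactol should open to the hydroxy aldehyde, which the formyl-stabilised ylide converts to the trisubstituted enal with E geometry (Wittig reaction of a stabilised ylide).

**Step 18**
Reactants: 24 (E)-2-methyl-4-[(1R,2S,3S,4S,4aS,8aS)-2,3,4-trihydroxy-2,5,5,8a-tetramethyldecahydronaphthalen-1-yl]but-2-enal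
Product: 25 (1R,2S,3S,4S,4aS,8aS)-2,5,5,8a-tetramethyl-1-[(2E)-3-methylpenta-2,4-dien-1-yl]decahydronaphthalene-2,3,4-triol
Conditions: Ph3PCH3Br, KN(SiMe3)2 (excess), THF, −78 to 0 °C
Reagents that add atoms: methyltriphenylphosphonium bromide, C[P+](c1ccccc1)(c1ccccc1)c1ccccc1.[Br-]
Why: Wittig methylenation of the enal with excess ylide should give the 12E,14-diene without changing the C12=C13 geometry, the deprotonated hydroxyls being inert at low temperature.

**Step 19**
Reactants: 25 (1R,2S,3S,4S,4aS,8aS)-2,5,5,8a-tetramethyl-1-[(2E)-3-methylpenta-2,4-dien-1-yl]decahydronaphthalene-2,3,4-triol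
Product: 26 (1R,2S,3S,4S,4aS,8aS)-2,4-dihydroxy-2,5,5,8a-tetramethyl-1-[(2E)-3-methylpenta-2,4-dien-1-yl]decahydronaphthalen-3-yl acetate (CNP0225877.1)
Conditions: Ac2O (1.2 equiv), pyridine, 0 °C
Reagents that add atoms: acetic anhydride, CC(=O)OC(C)=O
Why: Acylation should pick the equatorial secondary 7β-hydroxyl over the tertiary 8α-hydroxyl and the axial 6β-hydroxyl, which is flanked by three syn-axial methyl groups (sterically controlled selective acetylation).

**Compound list**

1 | cyclohex-2-en-1-one | O=C1C=CCCC1 | starting material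
2 | tert-butyl bromoacetate | CC(C)(C)OC(=O)CBr | starting material
3 | methylzinc (R)-3-methylcyclohex-1-en-1-olate | C[C@@H]1CCCC(O[Zn]C)=C1 | intermediate
4 | tert-butyl 2-[(1S,2R)-2-methyl-6-oxocyclohexyl]acetate | CC(C)(C)OC(=O)C[C@H]1[C@H](C)CCCC1=O | intermediate
5 | lithium (5R,6S)-6-(2-tert-butoxy-2-oxoethyl)-5-methylcyclohex-1-en-1-olate | CC(C)(C)OC(=O)C[C@H]1[C@H](C)CCC=C1O[Li] | intermediate
6 | tert-butyl 2-[(1S,6R)-6-methyl-2-oxocyclohex-3-en-1-yl]acetate | CC(C)(C)OC(=O)C[C@H]1[C@H](C)CC=CC1=O | intermediate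
7 | tert-butyl 2-[(1S,6R)-2-hydroxy-2,6-dimethylcyclohex-3-en-1-yl]acetate (both carbinol epimers) | CC(C)(C)OC(=O)C[C@H]1[C@H](C)CC=CC1(C)O | intermediate
8 | tert-butyl 2-[(1S,6R)-2,6-dimethyl-4-oxocyclohex-2-en-1-yl]acetate | CC(C)(C)OC(=O)C[C@H]1[C@H](C)CC(=O)C=C1C | intermediate
9 | tert-butyl 2-[(1S,4S,6R)-4-hydroxy-2,6-dimethylcyclohex-2-en-1-yl]acetate | CC(C)(C)OC(=O)C[C@H]1[C@H](C)C[C@H](O)C=C1C | intermediate
10 | tert-butyl 2-[(1R,2S,3R,5S,6R)-5-hydroxy-1,3-dimethylbicyclo[4.1.0]heptan-2-yl]acetate | CC(C)(C)OC(=O)C[C@H]1[C@H](C)C[C@H](O)[C@@H]2C[C@]12C | intermediate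
11 | tert-butyl 2-[(1R,2S,3R,6R)-1,3-dimethyl-5-oxobicyclo[4.1.0]heptan-2-yl]acetate | CC(C)(C)OC(=O)C[C@H]1[C@H](C)CC(=O)[C@@H]2C[C@]12C | intermediate
12 | (3-methylbut-2-en-1-yl)magnesium chloride | CC(C)=CC[Mg]Cl | starting material
13 | 2-isopropoxy-4,4,5,5-tetramethyl-1,3,2-dioxaborolane | CC(C)OB1OC(C)(C)C(C)(C)O1 | starting material
14 | 4,4,5,5-tetramethyl-2-(2-methylbut-3-en-2-yl)-1,3,2-dioxaborolane | C=CC(C)(C)B1OC(C)(C)C(C)(C)O1 | intermediate
15 | tert-butyl 2-[(1S,2R,4aS,8aR)-2,5,5,8a-tetramethyl-4-oxo-6-(4,4,5,5-tetramethyl-1,3,2-dioxaborolan-2-yl)decahydronaphthalen-1-yl]acetate (both epimers at the boron-bearing carbon) | CC(C)(C)OC(=O)C[C@H]1[C@H](C)CC(=O)[C@H]2C(C)(C)C(B3OC(C)(C)C(C)(C)O3)CC[C@@]21C | intermediate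
16 | tert-butyl 2-[(1S,2R,4aS,8aR)-2,5,5,8a-tetramethyl-4-oxodecahydronaphthalen-1-yl]acetate | CC(C)(C)OC(=O)C[C@H]1[C@H](C)CC(=O)[C@H]2C(C)(C)CCC[C@@]21C | intermediate
17 | tert-butyl 2-[(1S,4aS,8aR)-2,5,5,8a-tetramethyl-4-oxo-1,4,4a,5,6,7,8,8a-octahydronaphthalen-1-yl]acetate | CC(C)(C)OC(=O)C[C@H]1C(C)=CC(=O)[C@H]2C(C)(C)CCC[C@@]21C | intermediate
18 | tert-butyl 2-[(1S,4R,4aS,8aR)-4-hydroxy-2,5,5,8a-tetramethyl-1,4,4a,5,6,7,8,8a-octahydronaphthalen-1-yl]acetate | CC(C)(C)OC(=O)C[C@H]1C(C)=C[C@@H](O)[C@H]2C(C)(C)CCC[C@@]21C | intermediate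
19 | tert-butyl 2-[(1R,2S,3R,4S,4aS,8aS)-2,3,4-trihydroxy-2,5,5,8a-tetramethyldecahydronaphthalen-1-yl]acetate | CC(C)(C)OC(=O)C[C@H]1[C@](C)(O)[C@H](O)[C@@H](O)[C@H]2C(C)(C)CCC[C@@]21C | intermediate
20 | (3aS,4R,5S,5aS,9aS,9bR)-4,5-dihydroxy-3a,6,6,9a-tetramethyldecahydronaphtho[2,1-b]furan-2(1H)-one | O=C3C[C@H]1[C@](C)(O3)[C@H](O)[C@@H](O)[C@H]2C(C)(C)CCC[C@@]21C | intermediate
21 | (3aS,5S,5aS,9aS,9bR)-5-hydroxy-3a,6,6,9a-tetramethyloctahydronaphtho[2,1-b]furan-2,4-dione | O=C3C[C@H]1[C@](C)(O3)C(=O)[C@@H](O)[C@H]2C(C)(C)CCC[C@@]21C | intermediate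
22 | (3aS,4S,5S,5aS,9aS,9bR)-4,5-dihydroxy-3a,6,6,9a-tetramethyldecahydronaphtho[2,1-b]furan-2(1H)-one | O=C3C[C@H]1[C@](C)(O3)[C@@H](O)[C@@H](O)[C@H]2C(C)(C)CCC[C@@]21C | intermediate
23 | (3aS,4S,5S,5aS,9aS,9bR)-3a,6,6,9a-tetramethyldodecahydronaphtho[2,1-b]furan-2,4,5-triol (both anomers) | OC3C[C@H]1[C@](C)(O3)[C@@H](O)[C@@H](O)[C@H]2C(C)(C)CCC[C@@]21C | intermediate
24 | (E)-2-methyl-4-[(1R,2S,3S,4S,4aS,8aS)-2,3,4-trihydroxy-2,5,5,8a-tetramethyldecahydronaphthalen-1-yl]but-2-enal | O=C/C(C)=C/C[C@H]1[C@](C)(O)[C@@H](O)[C@@H](O)[C@H]2C(C)(C)CCC[C@@]21C | intermediate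
25 | (1R,2S,3S,4S,4aS,8aS)-2,5,5,8a-tetramethyl-1-[(2E)-3-methylpenta-2,4-dien-1-yl]decahydronaphthalene-2,3,4-triol | C=C/C(C)=C/C[C@H]1[C@](C)(O)[C@@H](O)[C@@H](O)[C@H]2C(C)(C)CCC[C@@]21C | intermediate
26 | (1R,2S,3S,4S,4aS,8aS)-2,4-dihydroxy-2,5,5,8a-tetramethyl-1-[(2E)-3-methylpenta-2,4-dien-1-yl]decahydronaphthalen-3-yl acetate | C=C/C(C)=C/C[C@H]1[C@](C)(O)[C@@H](OC(C)=O)[C@@H](O)[C@H]2C(C)(C)CCC[C@@]21C | target

**Step count and weak points**

Total step count: 19. Longest linear sequence: 18 steps (steps 1–7 and 9–19; step 8 is a one-step side branch).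

Steps most likely to fail:

1. Step 9 (proposed new method). What may go wrong: the ring-opened C1 radical may abstract hydrogen from the solvent or reclose faster than it adds to the unactivated alkene of 14; the cyclopropane may open at the ring-fusion bond instead (ring expansion); the secondary radical may close to a five-membered ring before boron migrates; the allylboronate may add to the ketone. Fallback with known chemistry, from 11 back to 16: Me3SiI (CH2Cl2, −40 °C, then Et3N) should open the same bond by iodide attack at C1 to give the γ-iodo silyl enol ether F1. Tin-hydride Giese addition of its C1 radical to but-3-en-2-one (Bu3SnH, AIBN, benzene, 80 °C) should give the methyl ketone F2, and MeLi at −78 °C the tertiary alcohol F3. TiCl4 (CH2Cl2, −78 °C) should then ionise the tertiary alcohol so that the cation is captured by the silyl enol ether carbon C5 (intramolecular Lewis-acid tert-alkylation of a silyl enol ether); DBU equilibration returns the route to 16.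

2. Step 14. What may go wrong: loss of site selectivity between the two secondary hydroxyls, over-oxidation to the 6,7-dione, or glycol cleavage next to the tertiary oxygen. Fallback, from 17 back to 22, which removes the need to tell two secondary alcohols apart: OsO4/N-methylmorpholine N-oxide dihydroxylation of the enone itself from the α-face should give the 7α,8α-dihydroxy-6-ketone F4. Dess–Martin oxidation of its only secondary alcohol should give the 6,7-diketone F5, and NaBH4 should reduce both carbonyls from the α-face to the 6β,7β,8α-triol ester F6. TFA then closes the lactone to 22.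

3. Step 17. What may go wrong: slow olefination of the masked aldehyde by the weakly nucleophilic formyl ylide, thermal decomposition on prolonged heating, and conjugate addition of the freed tertiary hydroxyl to the enal. Fallback, from 23 back to 24, olefinating at the ester oxidation level: ethyl 2-(triphenylphosphoranylidene)propanoate (benzene, 80 °C) should give the (E)-enoate F7, i-Bu2AlH (−78 °C) the allylic alcohol F8, and MnO2 (CH2Cl2, rt) the enal 24.

**Further compounds**

F1 | step 9 | tert-butyl 2-[2-(iodomethyl)-2,6-dimethyl-4-(trimethylsilyloxy)cyclohex-3-en-1-yl]acetate (γ-iodo silyl enol ether) | CC(C)(C)OC(=O)C[C@H]1[C@H](C)CC(O[Si](C)(C)C)=C[C@]1(C)CI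
F2 | step 9 | tert-butyl 2-[2,6-dimethyl-2-(4-oxopentyl)-4-(trimethylsilyloxy)cyclohex-3-en-1-yl]acetate (methyl ketone) | CC(C)(C)OC(=O)C[C@H]1[C@H](C)CC(O[Si](C)(C)C)=C[C@]1(C)CCCC(C)=O
F3 | step 9 | tert-butyl 2-[2-(4-hydroxy-4-methylpentyl)-2,6-dimethyl-4-(trimethylsilyloxy)cyclohex-3-en-1-yl]acetate (tertiary alcohol) | CC(C)(C)OC(=O)C[C@H]1[C@H](C)CC(O[Si](C)(C)C)=C[C@]1(C)CCCC(C)(C)O
F4 | step 14 | tert-butyl 2-[2,3-dihydroxy-2,5,5,8a-tetramethyl-4-oxodecahydronaphthalen-1-yl]acetate (7α,8α-dihydroxy-6-ketone) | CC(C)(C)OC(=O)C[C@H]1[C@](C)(O)[C@H](O)C(=O)[C@H]2C(C)(C)CCC[C@@]21C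
F5 | step 14 | tert-butyl 2-[2-hydroxy-2,5,5,8a-tetramethyl-3,4-dioxodecahydronaphthalen-1-yl]acetate (6,7-diketone) | CC(C)(C)OC(=O)C[C@H]1[C@](C)(O)C(=O)C(=O)[C@H]2C(C)(C)CCC[C@@]21C
F6 | step 14 | tert-butyl 2-[(1R,2S,3S,4S,4aS,8aS)-2,3,4-trihydroxy-2,5,5,8a-tetramethyldecahydronaphthalen-1-yl]acetate (6β,7β,8α-triol ester) | CC(C)(C)OC(=O)C[C@H]1[C@](C)(O)[C@@H](O)[C@@H](O)[C@H]2C(C)(C)CCC[C@@]21C
F7 | step 17 | ethyl (E)-2-methyl-4-[(1R,2S,3S,4S,4aS,8aS)-2,3,4-trihydroxy-2,5,5,8a-tetramethyldecahydronaphthalen-1-yl]but-2-enoate | CCOC(=O)/C(C)=C/C[C@H]1[C@](C)(O)[C@@H](O)[C@@H](O)[C@H]2C(C)(C)CCC[C@@]21C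
F8 | step 17 | (1R,2S,3S,4S,4aS,8aS)-1-[(E)-4-hydroxy-3-methylbut-2-en-1-yl]-2,5,5,8a-tetramethyldecahydronaphthalene-2,3,4-triol | OC/C(C)=C/C[C@H]1[C@](C)(O)[C@@H](O)[C@@H](O)[C@H]2C(C)(C)CCC[C@@]21C
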